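**Assumption:** Ageconyflavone C has no stereocentre or stereogenic double bond, so it is achiral and "single enantiomer" needs no stereocontrol; the SMILES therefore carry no stereodescriptors.

## Retrosynthetic overview

1. The pyranone ring is made last. Its aryl C8a–O1 bond comes from ketone-directed C–H oxygenation of the only free ortho C–H of a 2,3,4-trimethoxybenzoyl group, and the O1–C2 bond from acid cyclodehydration in the same flask.
2. The open-chain precursor is a 1,3-diaryl-1,3-diketone, cut at C3–C4 by a crossed Claisen condensation.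
3. Both benzene rings are bought intact: acetosyringone (B ring plus C2/C3) and methyl 2,3,4-trimethoxybenzoate (A ring plus C4). No protecting-group steps are used.

## Route

Step 1
Reactants: 1 acetosyringone (1-(4-hydroxy-3,5-dimethoxyphenyl)ethan-1-one); 2 methyl 2,3,4-trimethoxybenzoate
Product: 3 1-(4-hydroxy-3,5-dimethoxyphenyl)-3-(2,3,4-trimethoxyphenyl)propane-1,3-dione
Conditions: LiHMDS (3.3 equiv), THF, −78 °C → 50 °C; then 1 M HCl
Reagents that add atoms: none
Why: Crossed Claisen condensation in which the phenoxide/enolate dianion of 1 C-acylates with the non-enolisable ester 2 and is driven forward by deprotonation of the diketone formed (third equivalent of base); the phenoxide cannot be acylated irreversibly by a methyl ester, so no protection is needed.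

Step 2
Reactants: 3 1-(4-hydroxy-3,5-dimethoxyphenyl)-3-(2,3,4-trimethoxyphenyl)propane-1,3-dione
Product: 7 Ageconyflavone C (2-(4-hydroxy-3,5-dimethoxyphenyl)-5,6,7-trimethoxy-4H-chromen-4-one), via aryl trifluoroacetate 4 (not isolated), via bis(trifluoroacetate) 5 (not isolated), via hydroxy diketone 6 (not isolated)
Conditions: TFA/TFAA 9:1, rt, 15 min; Pd(TFA)2 (10 mol%), K2S2O8 (1.3 equiv), 60 °C, 4 h; then H2O, 60 °C, 1 h
Reagents that add atoms: trifluoroacetic acid OC(=O)C(F)(F)F (its oxygen becomes ring O1 of 7); trifluoroacetic anhydride O=C(OC(=O)C(F)(F)F)C(F)(F)F (CF3CO groups carried only by 4 and 5, lost before 7)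
Why: Proposed new method: a ketone-directed Pd(II)/Pd(IV) ortho-C–H trifluoroacetoxylation is run on a 1,3-diaryl-1,3-diketone and coupled in the same flask with chromone ring closure. TFAA first caps the oxidation-sensitive syringyl OH as its trifluoroacetate (4), and in TFA the diketone stays protonated and so does not lock Pd as an O,O-diketonate. The A-ring carbonyl then σ-binds Pd(TFA)2 and concerted metalation–deprotonation occurs at C6–H, which is the only ortho C–H of that ring and is unhindered, whereas both ortho C–H of the B ring are flanked by OMe. Persulfate oxidises the five-membered palladacycle to Pd(IV), and C–O reductive elimination with trifluoroacetate gives 5. Added water cleaves both aryl trifluoroacetates to 6, whose new phenol adds to the B-ring carbonyl and loses water to give 7. The closest known reactions are the Pd-catalysed ortho-hydroxylation of simple aryl ketones in TFA/TFAA with persulfate and the acid cyclodehydration that ends a Baker–Venkataraman flavone synthesis; the β-diketone substrate, the single-flask ring closure and the transient CF3CO protection are untested.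

## Compound list

1 | acetosyringone, 1-(4-hydroxy-3,5-dimethoxyphenyl)ethan-1-one | CC(=O)c1cc(OC)c(O)c(OC)c1 | starting material
2 | methyl 2,3,4-trimethoxybenzoate | COC(=O)c1ccc(OC)c(OC)c1OC | starting material
3 | 1-(4-hydroxy-3,5-dimethoxyphenyl)-3-(2,3,4-trimethoxyphenyl)propane-1,3-dione (largely enolised) | COc1cc(C(=O)CC(=O)c2ccc(OC)c(OC)c2OC)cc(OC)c1O | intermediate
4 | 2,6-dimethoxy-4-[3-oxo-3-(2,3,4-trimethoxyphenyl)propanoyl]phenyl trifluoroacetate | COc1cc(C(=O)CC(=O)c2ccc(OC)c(OC)c2OC)cc(OC)c1OC(=O)C(F)(F)F | intermediate
5 | 2,6-dimethoxy-4-{3-oxo-3-[2,3,4-trimethoxy-6-(trifluoroacetoxy)phenyl]propanoyl}phenyl trifluoroacetate | COc1cc(C(=O)CC(=O)c2c(OC(=O)C(F)(F)F)cc(OC)c(OC)c2OC)cc(OC)c1OC(=O)C(F)(F)F | intermediate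
6 | 1-(6-hydroxy-2,3,4-trimethoxyphenyl)-3-(4-hydroxy-3,5-dimethoxyphenyl)propane-1,3-dione | COc1cc(C(=O)CC(=O)c2c(O)cc(OC)c(OC)c2OC)cc(OC)c1O | intermediate
7 | Ageconyflavone C, 2-(4-hydroxy-3,5-dimethoxyphenyl)-5,6,7-trimethoxy-4H-chromen-4-one | COc1cc(-c2cc(=O)c3c(OC)c(OC)c(OC)cc3o2)cc(OC)c1O | target

## Summary and risks

Total step count: 2. Longest linear sequence: 2.

The route has only two steps, so both are ranked and there is no third.

**Most likely to fail: step 2 (the proposed new step).** Possible failures are oxygenation at the central carbon of the diketone, non-directed palladation at the electron-rich A-ring C5 or at a B-ring ortho position, and persulfate damage to the methoxyarenes. The fallback uses known chemistry with no C–H oxidation and sets out from 1. Claisen condensation of 1 with diethyl carbonate (NaH, THF, reflux) gives ethyl 3-(4-hydroxy-3,5-dimethoxyphenyl)-3-oxopropanoate F1. F1 is then fused neat at about 240 °C with 3,4,5-trimethoxyphenol (COc1cc(O)cc(OC)c1OC) in a thermal Mentzer pyrone synthesis. The aroylketene formed from F1 C-acylates the symmetrical phenol at a free position ortho to OH, giving 6, which cyclodehydrates in the melt. The fallback comes back to the route at 7.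

**Second: step 1.** The hindered, electron-rich ester 2 may acylate the dianion of 1 slowly, and the dianion may be poorly soluble. The fallback sets out from 1. Claisen–Schmidt condensation of 1 with 2,3,4-trimethoxybenzaldehyde (COc1ccc(C=O)c(OC)c1OC; KOH, EtOH, or HCl/EtOH) gives the chalcone (E)-1-(4-hydroxy-3,5-dimethoxyphenyl)-3-(2,3,4-trimethoxyphenyl)prop-2-en-1-one F2. Wacker–Tsuji oxidation of the enone (Na2PdCl4 cat., t-BuOOH, AcOH/H2O, 50 °C) puts the new carbonyl on the β-carbon. The fallback comes back to the route at 3.

## Further compounds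

F1 | step 2 | ethyl 3-(4-hydroxy-3,5-dimethoxyphenyl)-3-oxopropanoate | CCOC(=O)CC(=O)c1cc(OC)c(O)c(OC)c1
F2 | step 1 | (E)-1-(4-hydroxy-3,5-dimethoxyphenyl)-3-(2,3,4-trimethoxyphenyl)prop-2-en-1-one | COc1cc(C(=O)/C=C/c2ccc(OC)c(OC)c2OC)cc(OC)c1O
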